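**Retrosynthetic overview**
1. Target 9 ⇒ 2‑alkylpyrrole 7 by the C5–CHO disconnection (Vilsmeier–Haack formylation, last step).
2. The pyrrole of 7 (the only ring, closed in step 2) ⇒ symmetric icosanedinitrile 3 + a propanal homoenolate (d3) equivalent, Grignard 4. The key bond C2–C3 joins a nitrile carbon to an aldehyde β‑carbon, two carbons that are both normally electrophilic.
3. One C≡N of 3 supplies pyrrole C2 and N1; C3–C5 come from 4; the ring closes at N1–C5. The second C≡N of 3 is the nitrile of the target (desymmetrisation by mono‑addition).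
4. 3 ⇒ two molecules of undec‑10‑enenitrile 1 (self‑metathesis, then hydrogenation).

Assumption: the SMILES is read as 19‑(5‑formyl‑1H‑pyrrol‑2‑yl)nonadecanenitrile (18 CH2 between the ring and the nitrile carbon). It has no stereocentre, so no configuration has to be set; the E/Z mixture of 2 is erased by hydrogenation.

**Route**

Step 1
Reactants: 1 undec‑10‑enenitrile (two molecules)
Product: 3 icosanedinitrile, via icos‑10‑enedinitrile 2 (not isolated)
Conditions: Hoveyda–Grubbs II (0.5 mol %), 1,4‑benzoquinone (2 mol %), toluene, 60 °C, N2 sparge; then 10 % Pd/C, H2 (1 atm), EtOAc, rt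
Reagents that add atoms: none
Why: Olefin self‑metathesis of the terminal alkene is driven by loss of ethene and tolerates the remote nitrile (benzoquinone suppresses chain‑walking), and Pd/C hydrogenation at 1 atm then saturates the E/Z alkene without touching aliphatic nitriles; no stereocentre is formed.

Step 2
Reactants: 3 icosanedinitrile; 4 [2‑(1,3‑dioxan‑2‑yl)ethyl]magnesium bromide
Product: 7 19‑(1H‑pyrrol‑2‑yl)nonadecanenitrile, via N‑bromomagnesio ketimine 5 (not isolated), via NH‑ketimine acetal 6 (not isolated)
Conditions: 3 (3 equiv, excess recovered), 4 (0.5 M in THF, 1 equiv), CuBr·SMe2 (5 mol %), THF, 60 °C; then glacial AcOH, 100 °C (THF distilled off)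
Reagents that add atoms: none
Why: Proposed new method: the homoenolate Grignard 4 adds once to one of the two equivalent nitrile carbons of 3 (copper‑accelerated Grignard–nitrile addition; the threefold excess of 3 keeps bis‑addition near 10 %), AcOH protonates ketimide 5 to NH‑ketimine 6, and the imine nitrogen then attacks the oxocarbenium ion formed from the dioxane acetal and aromatises by loss of propane‑1,3‑diol, so the nitrile nitrogen becomes the pyrrole nitrogen; the closest known reactions are Grignard addition to nitriles (ketone synthesis) and the Paal–Knorr/Clauson–Kaas condensation of 4‑oxo‑acetals with ammonia; no stereocentre is formed.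

Step 3
Reactants: 7 19‑(1H‑pyrrol‑2‑yl)nonadecanenitrile
Product: 9 19‑(5‑formyl‑1H‑pyrrol‑2‑yl)nonadecanenitrile, via Vilsmeier iminium chloride 8 (not isolated)
Conditions: POCl3 (1.1 equiv), DMF (1.5 equiv), ClCH2CH2Cl, 0 → 40 °C; then aq NaOAc, 80 °C, 15 min
Reagents that add atoms: N,N‑dimethylformamide CN(C)C=O; water O
Why: Vilsmeier–Haack formylation: the chloroiminium electrophile attacks the only free α‑position (C5) of the electron‑rich 2‑alkylpyrrole, the nitrile is inert, and buffered hydrolysis of iminium 8 releases the aldehyde; the product is achiral.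

**Compound list**
1 | undec‑10‑enenitrile | C=CCCCCCCCCC#N | starting material
2 | icos‑10‑enedinitrile (E/Z mixture, E drawn) | N#CCCCCCCCC/C=C/CCCCCCCCC#N | intermediate (not isolated)
3 | icosanedinitrile | N#CCCCCCCCCCCCCCCCCCCC#N | intermediate
4 | [2‑(1,3‑dioxan‑2‑yl)ethyl]magnesium bromide (commercial 0.5 M THF solution) | Br[Mg]CCC1OCCCO1 | starting material
5 | N‑bromomagnesio derivative of 22‑(1,3‑dioxan‑2‑yl)‑20‑iminodocosanenitrile | N#CCCCCCCCCCCCCCCCCCCC(=N[Mg]Br)CCC1OCCCO1 | intermediate (not isolated)
6 | 22‑(1,3‑dioxan‑2‑yl)‑20‑iminodocosanenitrile | N#CCCCCCCCCCCCCCCCCCCC(=N)CCC1OCCCO1 | intermediate (not isolated)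
7 | 19‑(1H‑pyrrol‑2‑yl)nonadecanenitrile | N#CCCCCCCCCCCCCCCCCCCc1ccc[nH]1 | intermediate
8 | {[5‑(18‑cyanooctadecyl)‑1H‑pyrrol‑2‑yl]methylidene}dimethylammonium chloride | C[N+](C)=Cc1ccc(CCCCCCCCCCCCCCCCCCC#N)[nH]1.[Cl-] | intermediate (not isolated)
9 | 19‑(5‑formyl‑1H‑pyrrol‑2‑yl)nonadecanenitrile (mycalenitrile 14; no stereocentre) | N#CCCCCCCCCCCCCCCCCCCc1ccc(C=O)[nH]1 | target

**Count and risks**
Total steps: 3. Longest linear sequence: 3.

Steps most likely to fail, most risky first:

Step 2 (mono‑addition of 4 to the dinitrile and ring closure in the same flask). The risks are α‑deprotonation of the nitrile instead of addition, and hydrolysis of ketimine 6 before it cyclises. The fallback sets out from 3 and comes back at 7; the homoenolate then meets an aldehyde instead of a nitrile and the ring nitrogen comes from ammonia. Partial reduction of 3 with DIBAL‑H (1 equiv, toluene, −78 °C, excess 3 recycled) gives 20‑oxoicosanenitrile F1. Grignard 4 adds to the aldehyde of F1 at −78 °C, where the nitrile is untouched, to give racemic 22‑(1,3‑dioxan‑2‑yl)‑20‑hydroxydocosanenitrile F2. Dess–Martin oxidation removes that stereocentre and gives 22‑(1,3‑dioxan‑2‑yl)‑20‑oxodocosanenitrile F3. A classical Paal–Knorr condensation of F3 with NH4OAc in AcOH/H2O at 100 °C gives 7. If only the ring closure of step 2 is at fault, an aqueous NH4Cl quench of step 2 gives the same F3 directly.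

Step 1 (self‑metathesis next to a coordinating nitrile; double‑bond migration would give inseparable chain‑shortened homologues). The fallback sets out from 1 and comes back at 3, replacing metathesis by a radical dimerisation. Hydroboration of 1 with 9‑BBN and oxidation with sodium perborate (which spares the nitrile) gives 11‑hydroxyundecanenitrile F4. TEMPO/NaOCl/NaClO2 oxidation gives 10‑cyanodecanoic acid F5. Kolbe electrolysis of F5 (Pt electrodes, MeOH, partly neutralised with NaOMe, 45 °C) couples two 9‑cyanononyl radicals to 3.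

Step 3 (acid‑promoted oligomerisation of the sensitive NH‑pyrrole 7 under POCl3/DMF). The fallback sets out from 7 and comes back at 9; it brings the formyl carbon in as a thioacetal under non‑acidic conditions and unmasks it afterwards. 7 reacts with 1,3‑dithian‑2‑ylium tetrafluoroborate (pyridine, MeCN, 0 °C) at C5 to give 19‑[5‑(1,3‑dithian‑2‑yl)‑1H‑pyrrol‑2‑yl]nonadecanenitrile F6. MeI/CaCO3 in aqueous MeCN at 45 °C hydrolyses F6 to 9.

**Further compounds**
F1 | step 2 | 20‑oxoicosanenitrile | N#CCCCCCCCCCCCCCCCCCCC=O
F2 | step 2 | 22‑(1,3‑dioxan‑2‑yl)‑20‑hydroxydocosanenitrile (racemic) | N#CCCCCCCCCCCCCCCCCCCC(O)CCC1OCCCO1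
F3 | step 2 | 22‑(1,3‑dioxan‑2‑yl)‑20‑oxodocosanenitrile | N#CCCCCCCCCCCCCCCCCCCC(=O)CCC1OCCCO1
F4 | step 1 | 11‑hydroxyundecanenitrile | N#CCCCCCCCCCCO
F5 | step 1 | 10‑cyanodecanoic acid | N#CCCCCCCCCCC(=O)O
F6 | step 3 | 19‑[5‑(1,3‑dithian‑2‑yl)‑1H‑pyrrol‑2‑yl]nonadecanenitrile | N#CCCCCCCCCCCCCCCCCCCc1ccc(C2SCCCS2)[nH]1
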